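**Plan**

1. Retrosynthesis: after removal of three MOM ethers, the pyran bonds O1–C8a and C2–C3 are cut together. This gives a ring B aldehyde (C2 with O1) and a ring A 2-arylethylzinc reagent that carries bromine at C8a.
2. Enabling feature: O1 links the benzylic stereocentre C2 to the sp2 carbon C8a of ring A, C8a is ortho to the C4–C3 tether, and C3 is a plain methylene. One ring A block can therefore hold a C3 nucleophile and a C8a electrophile, and the aldehyde C=O is stitched in between them.
3. Ring A block from 2-bromo-4-hydroxybenzaldehyde 1: O-prenylation, methylenation, hydroboration, aromatic Claisen shift (1,1-dimethylallyl group), MOM, iodide, zinc insertion and capping of zinc with a (trimethylsilyl)methyl group. Ring B block from 2,3-dibromo-4,5-dihydroxybenzaldehyde 2: MOM, double Stille prenylation.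
4. Forward order: rings A and B are carried as separate arenes; the pyran ring arises last, in the union of the two blocks; deprotection ends the route.
5. Stereochemistry: C2 (S) is the only stereocentre. It comes from catalyst-controlled Si-face alkyl transfer to the aldehyde and is retained in the C–O ring closure and the deprotection.

Key step: step 10

Remark: 1 and 2 are taken as purchasable benzaldehydes.

**Route**

Step 1
Reactants: 1 2-bromo-4-hydroxybenzaldehyde
Product: 3 2-bromo-4-[(3-methylbut-2-en-1-yl)oxy]benzaldehyde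
Conditions: prenyl bromide, K2CO3, acetone, reflux
Reagents that add atoms: prenyl bromide (1-bromo-3-methylbut-2-ene), CC(C)=CCBr
Why: Williamson ether synthesis: the phenoxide formed by K2CO3 displaces the primary allylic bromide by SN2 at oxygen, and no other nucleophile is present.

Step 2
Reactants: 3 2-bromo-4-[(3-methylbut-2-en-1-yl)oxy]benzaldehyde
Product: 4 2-bromo-1-ethenyl-4-[(3-methylbut-2-en-1-yl)oxy]benzene
Conditions: Ph3PCH3Br, KOt-Bu, THF, 0 °C to rt
Reagents that add atoms: methyltriphenylphosphonium bromide, C[P+](c1ccccc1)(c1ccccc1)c1ccccc1.[Br-]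
Why: Wittig methylenation of the aryl aldehyde by the non-stabilised ylide; the aryl bromide and the allyl aryl ether are inert to it.

Step 3
Reactants: 4 2-bromo-1-ethenyl-4-[(3-methylbut-2-en-1-yl)oxy]benzene
Product: 6 2-{2-bromo-4-[(3-methylbut-2-en-1-yl)oxy]phenyl}ethan-1-ol, via alkylborane 5 (not isolated)
Conditions: 9-BBN, THF, 0 °C to rt; then NaOH, H2O2, 0 °C
Reagents that add atoms: 9-borabicyclo[3.3.1]nonane, B1C2CCCC1CCC2 (boron of 5); hydrogen peroxide, OO (hydroxyl oxygen of 6)
Why: Hydroboration–oxidation: 9-BBN adds anti-Markovnikov to the monosubstituted styrene C=C much faster than to the trisubstituted prenyl C=C, and alkaline peroxide turns C–B into C–OH with the aryl bromide untouched.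

Step 4
Reactants: 6 2-{2-bromo-4-[(3-methylbut-2-en-1-yl)oxy]phenyl}ethan-1-ol
Product: 7 2-[2-bromo-4-hydroxy-5-(2-methylbut-3-en-2-yl)phenyl]ethan-1-ol
Conditions: PhNEt2, 190 °C, sealed tube
Reagents that add atoms: none
Why: Aromatic Claisen rearrangement: the concerted [3,3] shift converts the O-prenyl ether into the C-bound 2-methylbut-3-en-2-yl phenol, and the new quaternary carbon should prefer the ortho carbon para to bromine because the other ortho carbon is buttressed by the bromine atom.

Step 5
Reactants: 7 2-[2-bromo-4-hydroxy-5-(2-methylbut-3-en-2-yl)phenyl]ethan-1-ol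
Product: 8 2-[2-bromo-4-(methoxymethoxy)-5-(2-methylbut-3-en-2-yl)phenyl]ethan-1-ol
Conditions: MOMCl, K2CO3, acetone, rt
Reagents that add atoms: chloromethyl methyl ether, COCCl
Why: Phenol-selective Williamson-type O-alkylation: K2CO3 ionises the phenol but not the primary alcohol, so only the phenoxide attacks MOMCl.

Step 6
Reactants: 8 2-[2-bromo-4-(methoxymethoxy)-5-(2-methylbut-3-en-2-yl)phenyl]ethan-1-ol
Product: 9 1-bromo-2-(2-iodoethyl)-5-(methoxymethoxy)-4-(2-methylbut-3-en-2-yl)benzene
Conditions: PPh3, I2, imidazole, CH2Cl2, 0 °C to rt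
Reagents that add atoms: iodine, II
Why: Appel-type iodination: the primary alcohol is activated as an alkoxyphosphonium ion and displaced by iodide by SN2, with imidazole keeping the medium non-acidic for the MOM acetal.

Step 7
Reactants: 9 1-bromo-2-(2-iodoethyl)-5-(methoxymethoxy)-4-(2-methylbut-3-en-2-yl)benzene
Product: 11 {2-[2-bromo-4-(methoxymethoxy)-5-(2-methylbut-3-en-2-yl)phenyl]ethyl}[(trimethylsilyl)methyl]zinc, via alkylzinc iodide 10 (not isolated)
Conditions: Zn dust (activated with BrCH2CH2Br and Me3SiCl), THF, 35 °C; then Me3SiCH2Li (0.98 equiv, pentane), −78 °C to 0 °C; THF removed in vacuo, residue taken up in toluene, LiI filtered off under argon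
Reagents that add atoms: zinc, [Zn]; (trimethylsilyl)methyllithium, [Li]C[Si](C)(C)C
Why: Direct insertion of activated zinc into the primary C–I bond gives the alkylzinc iodide without touching the aryl bromide, the acetal or the alkenes, and transmetalation with slightly less than one equivalent of Me3SiCH2Li replaces iodide on zinc by the non-transferable (trimethylsilyl)methyl group, so that the mixed dialkylzinc holds a single 2-arylethyl group that can be delivered completely.

Step 8
Reactants: 2 2,3-dibromo-4,5-dihydroxybenzaldehyde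
Product: 12 2,3-dibromo-4,5-bis(methoxymethoxy)benzaldehyde
Conditions: MOMCl (2.5 equiv), K2CO3, DMF, 0 °C to rt
Reagents that add atoms: chloromethyl methyl ether, COCCl
Why: Williamson-type double O-alkylation of the catechol; the MOM ethers later resist zinc reagents and carbonate base.

Step 9
Reactants: 12 2,3-dibromo-4,5-bis(methoxymethoxy)benzaldehyde
Product: 13 4,5-bis(methoxymethoxy)-2,3-bis(3-methylbut-2-en-1-yl)benzaldehyde
Conditions: tributyl(3-methylbut-2-en-1-yl)stannane (3 equiv), Pd(PPh3)4 (10 mol %), DMF, 100 °C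
Reagents that add atoms: tributyl(3-methylbut-2-en-1-yl)stannane, CC(C)=CC[Sn](CCCC)(CCCC)CCCC
Why: Twofold Migita–Kosugi–Stille coupling: the allylstannane does not add to the free aldehyde without a Lewis acid, the C–Br bond ortho to the formyl group reacts first, and transmetalation at the tin-bearing CH2 should give the linear 3-methylbut-2-enyl groups.

Step 10
Reactants: 11 {2-[2-bromo-4-(methoxymethoxy)-5-(2-methylbut-3-en-2-yl)phenyl]ethyl}[(trimethylsilyl)methyl]zinc; 13 4,5-bis(methoxymethoxy)-2,3-bis(3-methylbut-2-en-1-yl)benzaldehyde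
Product: 16 (2S)-2-[4,5-bis(methoxymethoxy)-2,3-bis(3-methylbut-2-en-1-yl)phenyl]-7-(methoxymethoxy)-6-(2-methylbut-3-en-2-yl)-3,4-dihydro-2H-1-benzopyran, via zinc alkoxide 14 (not isolated), via bromo carbinol 15 (not isolated)
Conditions: 11 (1.3 equiv), (2S)-(−)-3-exo-morpholinoisoborneol (8 mol %), N,N,N',N'-tetraethylethylenediamine (0.3 equiv), toluene, 0 °C to rt; then AcOH, 0 °C; then Cs2CO3, Pd(OAc)2 (5 mol %), 2-(di-tert-butylphosphino)-1,1'-binaphthyl (6 mol %), 80 °C, same flask
Reagents that add atoms: none
Why: The zinc aminoalkoxide formed from the chiral amino alcohol binds the mixed reagent 11 and aldehyde 13 in a bimetallic six-membered transition state and hands the 2-arylethyl group, not the non-transferable (trimethylsilyl)methyl group, to the Si face of the C=O (C2–C3 bond, alkoxide 14). Acetic acid then cleaves the C–Zn and O–Zn bonds to give carbinol 15, and oxidative addition of zerovalent palladium into C8a–Br, bromide/alkoxide exchange at divalent palladium and C–O reductive elimination form O1–C8a. The closest known reaction types are the catalytic enantioselective addition of dialkylzincs and of mixed alkyl[(trimethylsilyl)methyl]zinc reagents to aryl aldehydes and the Buchwald–Hartwig-type intramolecular aryl etherification of secondary alcohols, run here in one flask as a formal [4+2] annulation of the aldehyde C=O across C3 and C8a. The pyran ring closes by reductive elimination from a seven-membered oxapalladacycle, a six-membered closure at the aryl carbon. C2 is set by the catalyst (this amino alcohol series delivers alkyl to the Si face of aryl aldehydes, which means S here because the aryl group outranks the new CH2) and is carried through the C–O coupling with retention, since no bond to C2 is broken. The step needs face selectivity, alkyl transfer to the aldehyde only, and reductive elimination faster than beta-hydride elimination of the palladium alkoxide: the first rests on the catalyst and on the diamine that masks residual lithium iodide (no salt-promoted racemic background), the second on the inertness of Ar–Br, acetal and alkene groups to the zinc reagent and on protonolysis of every C–Zn bond before palladium is added (no Negishi pathway), the third on the bulky di-tert-butyl biaryl phosphine and on bromine sitting ortho to the tether, which leaves the six-membered closure as the only intramolecular option.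

Step 11
Reactants: 16 (2S)-2-[4,5-bis(methoxymethoxy)-2,3-bis(3-methylbut-2-en-1-yl)phenyl]-7-(methoxymethoxy)-6-(2-methylbut-3-en-2-yl)-3,4-dihydro-2H-1-benzopyran
Product: 17 Kazinol E, (2S)-2-[4,5-dihydroxy-2,3-bis(3-methylbut-2-en-1-yl)phenyl]-6-(2-methylbut-3-en-2-yl)-3,4-dihydro-2H-1-benzopyran-7-ol
Conditions: HCl (0.3 M) in MeOH, 0 °C to rt
Reagents that add atoms: none
Why: Acid-catalysed acetal exchange: dilute anhydrous HCl in methanol transfers the three methoxymethyl groups to methanol at or below room temperature, which should be mild enough to leave the prenyl groups, the 1,1-dimethylallyl group and the benzylic C2–O bond (hence the C2 configuration) untouched.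

**Compound list**

1 | 2-bromo-4-hydroxybenzaldehyde | O=Cc1ccc(O)cc1Br | starting material
2 | 2,3-dibromo-4,5-dihydroxybenzaldehyde | O=Cc1cc(O)c(O)c(Br)c1Br | starting material
3 | 2-bromo-4-[(3-methylbut-2-en-1-yl)oxy]benzaldehyde | O=Cc1ccc(OCC=C(C)C)cc1Br | intermediate
4 | 2-bromo-1-ethenyl-4-[(3-methylbut-2-en-1-yl)oxy]benzene | C=Cc1ccc(OCC=C(C)C)cc1Br | intermediate
5 | 9-(2-{2-bromo-4-[(3-methylbut-2-en-1-yl)oxy]phenyl}ethyl)-9-borabicyclo[3.3.1]nonane (alkylborane, not isolated) | CC(C)=CCOc1ccc(CCB2C3CCCC2CCC3)c(Br)c1 | intermediate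
6 | 2-{2-bromo-4-[(3-methylbut-2-en-1-yl)oxy]phenyl}ethan-1-ol | OCCc1ccc(OCC=C(C)C)cc1Br | intermediate
7 | 2-[2-bromo-4-hydroxy-5-(2-methylbut-3-en-2-yl)phenyl]ethan-1-ol | OCCc1cc(C(C)(C)C=C)c(O)cc1Br | intermediate
8 | 2-[2-bromo-4-(methoxymethoxy)-5-(2-methylbut-3-en-2-yl)phenyl]ethan-1-ol | OCCc1cc(C(C)(C)C=C)c(OCOC)cc1Br | intermediate
9 | 1-bromo-2-(2-iodoethyl)-5-(methoxymethoxy)-4-(2-methylbut-3-en-2-yl)benzene | ICCc1cc(C(C)(C)C=C)c(OCOC)cc1Br | intermediate
10 | {2-[2-bromo-4-(methoxymethoxy)-5-(2-methylbut-3-en-2-yl)phenyl]ethyl}(iodo)zinc (alkylzinc iodide, not isolated) | C=CC(C)(C)c1cc(CC[Zn]I)c(Br)cc1OCOC | intermediate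
11 | {2-[2-bromo-4-(methoxymethoxy)-5-(2-methylbut-3-en-2-yl)phenyl]ethyl}[(trimethylsilyl)methyl]zinc | C=CC(C)(C)c1cc(CC[Zn]C[Si](C)(C)C)c(Br)cc1OCOC | intermediate
12 | 2,3-dibromo-4,5-bis(methoxymethoxy)benzaldehyde | O=Cc1cc(OCOC)c(OCOC)c(Br)c1Br | intermediate
13 | 4,5-bis(methoxymethoxy)-2,3-bis(3-methylbut-2-en-1-yl)benzaldehyde | O=Cc1cc(OCOC)c(OCOC)c(CC=C(C)C)c1CC=C(C)C | intermediate
14 | (S)-zinc alkoxide: the alkoxide oxygen of 15 bound to zinc, which still carries the (trimethylsilyl)methyl group (not isolated) | C[Si](C)(C)C[Zn]O[C@H](c1cc(OCOC)c(OCOC)c(CC=C(C)C)c1CC=C(C)C)CCc1cc(C(C)(C)C=C)c(OCOC)cc1Br | intermediate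
15 | (1S)-3-[2-bromo-4-(methoxymethoxy)-5-(2-methylbut-3-en-2-yl)phenyl]-1-[4,5-bis(methoxymethoxy)-2,3-bis(3-methylbut-2-en-1-yl)phenyl]propan-1-ol (not isolated) | O[C@H](c1cc(OCOC)c(OCOC)c(CC=C(C)C)c1CC=C(C)C)CCc1cc(C(C)(C)C=C)c(OCOC)cc1Br | intermediate
16 | (2S)-2-[4,5-bis(methoxymethoxy)-2,3-bis(3-methylbut-2-en-1-yl)phenyl]-7-(methoxymethoxy)-6-(2-methylbut-3-en-2-yl)-3,4-dihydro-2H-1-benzopyran | C=CC(C)(C)c1cc2c(cc1OCOC)O[C@H](c1cc(OCOC)c(OCOC)c(CC=C(C)C)c1CC=C(C)C)CC2 | intermediate
17 | Kazinol E, (2S)-2-[4,5-dihydroxy-2,3-bis(3-methylbut-2-en-1-yl)phenyl]-6-(2-methylbut-3-en-2-yl)-3,4-dihydro-2H-1-benzopyran-7-ol | C=CC(C)(C)c1cc2c(cc1O)O[C@H](c1cc(O)c(O)c(CC=C(C)C)c1CC=C(C)C)CC2 | target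

**Step count and risks**

Total steps: 11. Longest linear sequence: 9 steps (steps 1 to 7, then 10 and 11).

Steps most likely to fail:

1. Step 10. What may go wrong: slow or poorly face-selective alkyl transfer from the mixed zinc reagent to the hindered, electron-rich aldehyde; residual lithium salt opening a racemic background path; zinc and acetate salts slowing the palladium cycle; beta-hydride elimination at the palladium alkoxide. Fallback (stereocentre set by ketone reduction, ring closed in a separate operation): the route is left at 11 and 13. Addition of 11 to 13 promoted by achiral Ti(OiPr)4 (toluene, −20 °C to rt), followed by aqueous NH4Cl work-up, should give racemic 3-[2-bromo-4-(methoxymethoxy)-5-(2-methylbut-3-en-2-yl)phenyl]-1-[4,5-bis(methoxymethoxy)-2,3-bis(3-methylbut-2-en-1-yl)phenyl]propan-1-ol F1. Dess–Martin periodinane (CH2Cl2, NaHCO3) should give 3-[2-bromo-4-(methoxymethoxy)-5-(2-methylbut-3-en-2-yl)phenyl]-1-[4,5-bis(methoxymethoxy)-2,3-bis(3-methylbut-2-en-1-yl)phenyl]propan-1-one F2. Noyori asymmetric transfer hydrogenation with RuCl(p-cymene)[(S,S)-TsDPEN] in HCO2H/Et3N should return the (S)-carbinol 15, this time isolated. A separate aryl etherification (Pd(OAc)2, the same phosphine, Cs2CO3, toluene, 80 °C) closes the pyran ring, and the route is rejoined at 16.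

2. Step 4. What may go wrong: migration of the allyl unit to the ortho carbon next to bromine, onward abnormal Claisen shifts at 190 °C, or cyclisation of the product phenol onto its own allyl group. Fallback (the quaternary aryl–carbon bond made by cross-coupling at a position fixed by halogenation): the route is left at 1. N-Iodosuccinimide (MeCN, cat. CF3CO2H) should iodinate the unhindered carbon ortho to the hydroxyl to give 2-bromo-4-hydroxy-5-iodobenzaldehyde F3. MOMCl/K2CO3 gives 2-bromo-5-iodo-4-(methoxymethoxy)benzaldehyde F4. Wittig methylenation gives 1-bromo-2-ethenyl-4-iodo-5-(methoxymethoxy)benzene F5. 9-BBN gives 9-{2-[2-bromo-5-iodo-4-(methoxymethoxy)phenyl]ethyl}-9-borabicyclo[3.3.1]nonane F6, and NaOH/H2O2 then gives 2-[2-bromo-5-iodo-4-(methoxymethoxy)phenyl]ethan-1-ol F7. A branch-selective (gamma-selective) Suzuki–Miyaura coupling of the C–I bond with prenylboronic acid pinacol ester (Pd(OAc)2, bulky dialkylbiarylphosphine, K3PO4, aqueous THF) installs the 2-methylbut-3-en-2-yl group and rejoins the route at 8.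

3. Step 9. What may go wrong: stalling of the second oxidative addition at the hindered, electron-rich C–Br bond, protodebromination, or allyl transposition that gives a 1,1-dimethylallyl isomer. Fallback (aldehyde taken to the alcohol level so that an allylzinc reagent can be used): the route is left at 12. NaBH4 (MeOH, 0 °C) gives [2,3-dibromo-4,5-bis(methoxymethoxy)phenyl]methanol F8. A double linear-selective Negishi coupling with (3-methylbut-2-en-1-yl)zinc bromide (Pd(OAc)2, CPhos, THF, rt; one extra equivalent of the zinc reagent is spent on the hydroxyl) gives [4,5-bis(methoxymethoxy)-2,3-bis(3-methylbut-2-en-1-yl)phenyl]methanol F9. MnO2 (CH2Cl2, rt) oxidises the benzylic alcohol, and the route is rejoined at 13.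

**Further compounds**

F1 | step 10 | racemic 3-[2-bromo-4-(methoxymethoxy)-5-(2-methylbut-3-en-2-yl)phenyl]-1-[4,5-bis(methoxymethoxy)-2,3-bis(3-methylbut-2-en-1-yl)phenyl]propan-1-ol | OC(c1cc(OCOC)c(OCOC)c(CC=C(C)C)c1CC=C(C)C)CCc1cc(C(C)(C)C=C)c(OCOC)cc1Br
F2 | step 10 | 3-[2-bromo-4-(methoxymethoxy)-5-(2-methylbut-3-en-2-yl)phenyl]-1-[4,5-bis(methoxymethoxy)-2,3-bis(3-methylbut-2-en-1-yl)phenyl]propan-1-one | O=C(c1cc(OCOC)c(OCOC)c(CC=C(C)C)c1CC=C(C)C)CCc1cc(C(C)(C)C=C)c(OCOC)cc1Br
F3 | step 4 | 2-bromo-4-hydroxy-5-iodobenzaldehyde | O=Cc1cc(I)c(O)cc1Br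
F4 | step 4 | 2-bromo-5-iodo-4-(methoxymethoxy)benzaldehyde | O=Cc1cc(I)c(OCOC)cc1Br
F5 | step 4 | 1-bromo-2-ethenyl-4-iodo-5-(methoxymethoxy)benzene | C=Cc1cc(I)c(OCOC)cc1Br
F6 | step 4 | 9-{2-[2-bromo-5-iodo-4-(methoxymethoxy)phenyl]ethyl}-9-borabicyclo[3.3.1]nonane | COCOc1cc(Br)c(CCB2C3CCCC2CCC3)cc1I
F7 | step 4 | 2-[2-bromo-5-iodo-4-(methoxymethoxy)phenyl]ethan-1-ol | OCCc1cc(I)c(OCOC)cc1Br
F8 | step 9 | [2,3-dibromo-4,5-bis(methoxymethoxy)phenyl]methanol | OCc1cc(OCOC)c(OCOC)c(Br)c1Br
F9 | step 9 | [4,5-bis(methoxymethoxy)-2,3-bis(3-methylbut-2-en-1-yl)phenyl]methanol | OCc1cc(OCOC)c(OCOC)c(CC=C(C)C)c1CC=C(C)C
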